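**Retrosynthetic overview**

1. The two gallates go on last, by Steglich acylation of the 5- and 4'-phenols with tri-O-benzylgallic acid followed by one global hydrogenolysis. The 5- and 4'-oxygens are therefore carried as MOM ethers and the 7-, 3'- and 3-oxygens as benzyl ethers.
2. The structural feature used is ring C (O1, C2, C3, C4, C4a, C8a), which is the formal [4+2] adduct of a ring A o-quinone methide (O1=C8a–C4a=C4) and a ring B styrene C2=C3 whose C3 already carries oxygen. Cutting O1–C2 and C3–C4 gives a ring A salicyl alcohol and an (E)-2-arylethenyl acetate.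
3. The diene precursor comes from 2,4,6-trihydroxybenzaldehyde (4-O-benzylation, mono-MOM protection, NaBH4 reduction). The dienophile comes from 3,4-dihydroxybenzaldehyde (4-O-MOM, 3-O-benzyl, boron–Wittig olefination, trifluoroborate, copper-catalysed acetoxylation).
4. Rings A and B are bought with the aldehydes. Ring C is the only ring built, in the cycloaddition, which also sets C2 and C3 (2,3-trans, 2R,3S).

Key step: step 9

Assumption: the phosphoric acid antipode used in step 9 is the one that delivers the (2R,3S) adduct; the screen settles the choice.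
Assumption: 3,4,5-tris(benzyloxy)benzoic acid, the tri-O-benzyl ether of gallic acid, is a catalogue compound and is used as bought.

**Route**

Step 1
Reactants: 1 2,4,6-trihydroxybenzaldehyde
Product: 2 4-(benzyloxy)-2,6-dihydroxybenzaldehyde
Conditions: BnBr (1.0 equiv), NaHCO3, MeCN, 60 °C
Reagents that add atoms: benzyl bromide, BrCc1ccccc1
Why: The 4-hydroxyl is para to the formyl group and not chelated to it, so it is the most acidic and the weak base ionises it alone; regioselective Williamson etherification should give the 4-O-benzyl ether while the two hydrogen-bonded ortho hydroxyls stay free.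

Step 2
Reactants: 2 4-(benzyloxy)-2,6-dihydroxybenzaldehyde
Product: 3 4-(benzyloxy)-2-hydroxy-6-(methoxymethoxy)benzaldehyde
Conditions: MOMCl (1.05 equiv), K2CO3, acetone, 0 °C → rt
Reagents that add atoms: chloromethyl methyl ether, COCCl
Why: Williamson-type O-alkylation of one of two equivalent ortho hydroxyls; once the first is capped, the remaining one is locked in a hydrogen bond to the aldehyde and reacts much more slowly, so mono-protection is expected.

Step 3
Reactants: 3 4-(benzyloxy)-2-hydroxy-6-(methoxymethoxy)benzaldehyde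
Product: 4 5-(benzyloxy)-2-(hydroxymethyl)-3-(methoxymethoxy)phenol
Conditions: NaBH4, THF/MeOH, 0 °C; pH 7 phosphate buffer work-up; used at once
Reagents that add atoms: none
Why: Borohydride reduction of the aldehyde should give the salicyl alcohol; the cold, buffered work-up and immediate use avoid premature quinone methide formation from this electron-rich carbinol.

Step 4
Reactants: 5 3,4-dihydroxybenzaldehyde
Product: 6 3-hydroxy-4-(methoxymethoxy)benzaldehyde
Conditions: MOMCl (1.05 equiv), K2CO3, acetone, rt
Reagents that add atoms: chloromethyl methyl ether, COCCl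
Why: The 4-hydroxyl, para to the formyl group, is the more acidic of the two, so regioselective Williamson etherification with one equivalent of MOMCl should place the MOM group on O4.

Step 5
Reactants: 6 3-hydroxy-4-(methoxymethoxy)benzaldehyde
Product: 7 3-(benzyloxy)-4-(methoxymethoxy)benzaldehyde
Conditions: BnBr, K2CO3, DMF, 50 °C
Reagents that add atoms: benzyl bromide, BrCc1ccccc1
Why: Williamson etherification of the only remaining phenol; the MOM acetal and the aldehyde are inert to carbonate.

Step 6
Reactants: 7 3-(benzyloxy)-4-(methoxymethoxy)benzaldehyde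
Product: 8 2-[(E)-2-[3-(benzyloxy)-4-(methoxymethoxy)phenyl]ethenyl]-4,4,5,5-tetramethyl-1,3,2-dioxaborolane
Conditions: CH2(Bpin)2 (1.2 equiv), LiTMP (from 2,2,6,6-tetramethylpiperidine and n-BuLi), THF, 0 °C; then 7, −78 °C → rt
Reagents that add atoms: bis[(pinacolato)boryl]methane, CC1(C)OB(CB2OC(C)(C)C(C)(C)O2)OC1(C)C
Why: Boron–Wittig olefination: the lithiated geminal bis(boronate) adds to the non-enolisable aldehyde and syn-elimination of the boron–oxygen pair from the less hindered adduct should give the (E)-alkenylboronate.

Step 7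
Reactants: 8 the (E)-alkenyl pinacol boronate
Product: 9 potassium [(E)-2-[3-(benzyloxy)-4-(methoxymethoxy)phenyl]ethenyl]trifluoroborate
Conditions: KHF2 (aq., 4 equiv), MeOH, rt
Reagents that add atoms: potassium hydrogen difluoride, F.[F-].[K+]
Why: Ligand exchange at boron with bifluoride should convert the pinacol ester into the crystalline trifluoroborate with the alkene geometry untouched; the aryl MOM ether tolerates the mildly acidic medium at room temperature.

Step 8
Reactants: 9 the potassium (E)-alkenyltrifluoroborate
Product: 10 (E)-2-[3-(benzyloxy)-4-(methoxymethoxy)phenyl]ethenyl acetate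
Conditions: AcOH (3 equiv), Cu(OAc)2 (20 mol %), 4-(dimethylamino)pyridine (40 mol %), 4 Å MS, O2 (1 atm), MeCN, 40 °C
Reagents that add atoms: acetic acid, CC(=O)O
Why: Chan–Lam-type oxidative C–O coupling: the alkenyl group passes from boron to divalent copper with retention, oxidation to trivalent copper follows, and C–O reductive elimination with the carboxylate should give the (E)-enol acetate.

Step 9
Reactants: 4 5-(benzyloxy)-2-(hydroxymethyl)-3-(methoxymethoxy)phenol; 10 (E)-2-[3-(benzyloxy)-4-(methoxymethoxy)phenyl]ethenyl acetate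
Product: 12 (2R,3S)-7-(benzyloxy)-2-[3-(benzyloxy)-4-(methoxymethoxy)phenyl]-5-(methoxymethoxy)chroman-3-yl acetate, via o-quinone methide 11 (not isolated)
Conditions: 3,3'-bis(2,4,6-triisopropylphenyl)-1,1'-binaphthyl-2,2'-diyl hydrogen phosphate (10 mol %; the antipode that gives 2R,3S), 10 (2.0 equiv), 5 Å MS, toluene/CH2Cl2, −20 °C, 4 added slowly over 8 h
Reagents that add atoms: none
Why: Proposed new method: the phosphoric acid ionises the benzylic C–OH of 4, helped by the oxygen donors at C5 and C7, and the resulting quinone methide 11 stays hydrogen-bonded (or ion-paired) to the catalyst through its carbonyl oxygen; its 1-oxadiene (O1=C8a–C4a=C4) then adds the (E)-alkene of 10 in an inverse-demand, concerted but asynchronous oxa-[4+2] that restores the aromaticity of ring A. The closest known reaction types are the thermal or acid-promoted cycloadditions of o-quinone methides with (E)-β-substituted 4-alkoxystyrenes, which give 2,3-trans flavans, and the chiral phosphoric acid-catalysed [4+2] reactions of o-quinone methides with enamides and vinylphenols; an enol ester as the 2π partner under enantiocontrol is the untested part. Ring C is closed by intermolecular [4+2] annulation, C3–C4 forming ahead of O1–C2 (in the stepwise limit a conjugate addition followed by 6-exo-trig capture of the 4-alkoxybenzylic cation by the ring A oxygen). The step needs flavan and not isoflavan regiochemistry, and the substrate itself secures it: the 4-(methoxymethoxy)phenyl group stabilises positive charge at C2 far better than the acetoxy group could at C3, so the acetoxy-bearing carbon is the one that attacks the methylene terminus. The C2/C3 relationship follows from suprafacial addition across the (E)-alkene, which maps its geometry onto the 2,3-trans ring (a stepwise closure would reach the same diequatorial isomer), while the absolute sense at both centres must come from the 2,4,6-triisopropylphenyl pocket of the catalyst, which exposes one enantiotopic face of the alkene to the bound quinone methide. Self-condensation of the electron-rich quinone methide is held back by slow addition of 4 to an excess of 10, and because only the oxygen ortho to the carbinol is free, that oxygen becomes O1 and the MOM ether ends up at O5.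

Step 10
Reactants: 12 the (2R,3S)-chroman-3-yl acetate
Product: 13 (2R,3S)-7-(benzyloxy)-2-[3-(benzyloxy)-4-(methoxymethoxy)phenyl]-5-(methoxymethoxy)chroman-3-ol
Conditions: K2CO3 (0.2 equiv), MeOH/THF, rt
Reagents that add atoms: none
Why: Zemplén-type transesterification should remove the secondary acetate; no phenol is free, so C2 cannot epimerise through a B-ring quinone methide under the mild base.

Step 11
Reactants: 13 the (2R,3S)-chroman-3-ol
Product: 14 (2R,3S)-3,7-bis(benzyloxy)-2-[3-(benzyloxy)-4-(methoxymethoxy)phenyl]-5-(methoxymethoxy)chromane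
Conditions: NaH, BnBr, n-Bu4NI (cat.), DMF, 0 °C → rt
Reagents that add atoms: benzyl bromide, BrCc1ccccc1
Why: Williamson etherification of the secondary alkoxide; it replaces the acetate by a group that survives acid and acylation and leaves only in the final hydrogenolysis.

Step 12
Reactants: 14 the 3,7,3'-tri-O-benzyl-5,4'-di-O-MOM flavan
Product: 15 (2R,3S)-3,7-bis(benzyloxy)-2-[3-(benzyloxy)-4-hydroxyphenyl]chroman-5-ol
Conditions: HCl (1.25 M in MeOH), THF, 40 °C
Reagents that add atoms: none
Why: Acid-catalysed acetal methanolysis should remove both aryl MOM ethers, releasing exactly the 5- and 4'-phenols, while the benzyl ethers are untouched.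

Step 13
Reactants: 15 the 5,4'-diphenol; 16 3,4,5-tris(benzyloxy)benzoic acid
Product: 17 (2R,3S)-3,7-bis(benzyloxy)-2-[3-(benzyloxy)-4-{[3,4,5-tris(benzyloxy)benzoyl]oxy}phenyl]chroman-5-yl 3,4,5-tris(benzyloxy)benzoate
Conditions: 16 (2.4 equiv), dicyclohexylcarbodiimide (2.6 equiv), 4-(dimethylamino)pyridine (0.4 equiv), CH2Cl2, 0 °C → rt
Reagents that add atoms: none
Why: Steglich esterification through the O-acylisourea and acylpyridinium should acylate both free phenols; the 3-oxygen is blocked as its benzyl ether, so only O5 and O4' can react.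

Step 14
Reactants: 17 the nona-O-benzyl bis-gallate
Product: 18 catechin 5,4'-di-O-gallate, (2R,3S)-3,7-dihydroxy-2-[3-hydroxy-4-(3,4,5-trihydroxybenzoyloxy)phenyl]chroman-5-yl 3,4,5-trihydroxybenzoate
Conditions: H2 (1 atm), Pd(OH)2 on carbon, THF/EtOAc, rt; filtration, chromatography on Sephadex LH-20 with a base-free eluent
Reagents that add atoms: none
Why: Hydrogenolysis of all nine benzyl ethers in a neutral aprotic medium; aryl esters are inert to these conditions and the absence of base should suppress 4'→3' galloyl migration on the liberated catechol.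

**Compound list**

1 | 2,4,6-trihydroxybenzaldehyde | O=Cc1c(O)cc(O)cc1O | starting material
2 | 4-(benzyloxy)-2,6-dihydroxybenzaldehyde | O=Cc1c(O)cc(OCc2ccccc2)cc1O | intermediate
3 | 4-(benzyloxy)-2-hydroxy-6-(methoxymethoxy)benzaldehyde | O=Cc1c(O)cc(OCc2ccccc2)cc1OCOC | intermediate
4 | 5-(benzyloxy)-2-(hydroxymethyl)-3-(methoxymethoxy)phenol | OCc1c(O)cc(OCc2ccccc2)cc1OCOC | intermediate
5 | 3,4-dihydroxybenzaldehyde | O=Cc1ccc(O)c(O)c1 | starting material
6 | 3-hydroxy-4-(methoxymethoxy)benzaldehyde | O=Cc1ccc(OCOC)c(O)c1 | intermediate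
7 | 3-(benzyloxy)-4-(methoxymethoxy)benzaldehyde | O=Cc1ccc(OCOC)c(OCc2ccccc2)c1 | intermediate
8 | 2-[(E)-2-[3-(benzyloxy)-4-(methoxymethoxy)phenyl]ethenyl]-4,4,5,5-tetramethyl-1,3,2-dioxaborolane | CC1(C)OB(/C=C/c2ccc(OCOC)c(OCc3ccccc3)c2)OC1(C)C | intermediate
9 | potassium [(E)-2-[3-(benzyloxy)-4-(methoxymethoxy)phenyl]ethenyl]trifluoroborate | [K+].F[B-](F)(F)/C=C/c1ccc(OCOC)c(OCc2ccccc2)c1 | intermediate
10 | (E)-2-[3-(benzyloxy)-4-(methoxymethoxy)phenyl]ethenyl acetate | CC(=O)O/C=C/c1ccc(OCOC)c(OCc2ccccc2)c1 | intermediate
11 | ring A o-quinone methide, 3-(benzyloxy)-5-(methoxymethoxy)-6-methylidenecyclohexa-2,4-dien-1-one | C=C1C(=O)C=C(OCc2ccccc2)C=C1OCOC | intermediate (not isolated)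
12 | (2R,3S)-7-(benzyloxy)-2-[3-(benzyloxy)-4-(methoxymethoxy)phenyl]-5-(methoxymethoxy)chroman-3-yl acetate | COCOc1ccc([C@H]2Oc3cc(OCc4ccccc4)cc(OCOC)c3C[C@@H]2OC(C)=O)cc1OCc1ccccc1 | intermediate
13 | (2R,3S)-7-(benzyloxy)-2-[3-(benzyloxy)-4-(methoxymethoxy)phenyl]-5-(methoxymethoxy)chroman-3-ol | COCOc1ccc([C@H]2Oc3cc(OCc4ccccc4)cc(OCOC)c3C[C@@H]2O)cc1OCc1ccccc1 | intermediate
14 | (2R,3S)-3,7-bis(benzyloxy)-2-[3-(benzyloxy)-4-(methoxymethoxy)phenyl]-5-(methoxymethoxy)chromane | COCOc1ccc([C@H]2Oc3cc(OCc4ccccc4)cc(OCOC)c3C[C@@H]2OCc2ccccc2)cc1OCc1ccccc1 | intermediate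
15 | (2R,3S)-3,7-bis(benzyloxy)-2-[3-(benzyloxy)-4-hydroxyphenyl]chroman-5-ol | Oc1ccc([C@H]2Oc3cc(OCc4ccccc4)cc(O)c3C[C@@H]2OCc2ccccc2)cc1OCc1ccccc1 | intermediate
16 | 3,4,5-tris(benzyloxy)benzoic acid | OC(=O)c1cc(OCc2ccccc2)c(OCc2ccccc2)c(OCc2ccccc2)c1 | starting material
17 | (2R,3S)-3,7-bis(benzyloxy)-2-[3-(benzyloxy)-4-{[3,4,5-tris(benzyloxy)benzoyl]oxy}phenyl]chroman-5-yl 3,4,5-tris(benzyloxy)benzoate | O=C(Oc1ccc([C@H]2Oc3cc(OCc4ccccc4)cc(OC(=O)c4cc(OCc5ccccc5)c(OCc5ccccc5)c(OCc5ccccc5)c4)c3C[C@@H]2OCc2ccccc2)cc1OCc1ccccc1)c1cc(OCc2ccccc2)c(OCc2ccccc2)c(OCc2ccccc2)c1 | intermediate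
18 | catechin 5,4'-di-O-gallate | O=C(Oc1ccc([C@H]2Oc3cc(O)cc(OC(=O)c4cc(O)c(O)c(O)c4)c3C[C@@H]2O)cc1O)c1cc(O)c(O)c(O)c1 | target

**Step count and risk**

Total step count: 14. Longest linear sequence: 11 steps (steps 4 to 8, then 9 to 14).

Steps most likely to fail:

1. Step 9 (new method). Enantiofacial discrimination may be poor because the enol acetate offers the catalyst no hydrogen-bond contact. The electron-rich quinone methide may also be lost to Friedel–Crafts self-condensation, the regiochemistry may partly reverse, and a MOM ether may be lost to the acid. The fallback uses known reactions and sets out from 3 and 9. Heating them with dibenzylamine in DMF at 80 °C (Petasis-type condensation, loss of the amine and oxa-6π electrocyclisation) should give racemic 7-(benzyloxy)-2-[3-(benzyloxy)-4-(methoxymethoxy)phenyl]-5-(methoxymethoxy)-2H-chromene F1. Hydroboration with BH3·THF, directed to C3 by the styrene polarisation and anti to the 2-aryl group, should give the trans C3-alkylborane F2. Oxidation in the same flask with NaOH/H2O2 proceeds with retention to the racemic 2,3-trans flavan-3-ol F3. Preparative chromatography on a cellulose tris(3,5-dimethylphenylcarbamate) phase then separates the enantiomers; the (2S,3R) alcohol F4 is set aside and the (2R,3S) enantiomer is 13, where the route is rejoined (steps 9 and 10 are bypassed).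

2. Step 14. Galloyl migration from O4' to the newly freed O3', incomplete cleavage of nine benzyl ethers, or hydrogenolytic opening of the benzylic O1–C2 bond may occur. The fallback sets out from 17 and replaces hydrogenolysis by Lewis-acid dealkylation: BCl3 with pentamethylbenzene as cation scavenger in CH2Cl2 at −78 °C, then a methanol quench, which keeps the medium acidic and cold throughout. It returns directly at 18; no new compound arises on this path (entry F0).

3. Step 8. Protodeboronation or oxidative homocoupling of the electron-rich alkenylborate may compete, and the enol acetate may hydrolyse or lose its (E) geometry. The fallback sets out from 7. Claisen–Schmidt condensation with acetone (aq. NaOH, rt) should give (E)-4-[3-(benzyloxy)-4-(methoxymethoxy)phenyl]but-3-en-2-one F5. Baeyer–Villiger oxidation (mCPBA, NaHCO3, CH2Cl2, 0 °C), in which the alkenyl group migrates in preference to methyl with retention of geometry, should then give 10, where the route is rejoined (steps 6 to 8 are bypassed).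

**Further compounds**

F1 | step 9 | rac-7-(benzyloxy)-2-[3-(benzyloxy)-4-(methoxymethoxy)phenyl]-5-(methoxymethoxy)-2H-chromene | COCOc1ccc(C2Oc3cc(OCc4ccccc4)cc(OCOC)c3C=C2)cc1OCc1ccccc1
F2 | step 9 | rac-trans-[7-(benzyloxy)-2-[3-(benzyloxy)-4-(methoxymethoxy)phenyl]-5-(methoxymethoxy)chroman-3-yl]borane (drawn as the monoalkylborane, both enantiomers) | COCOc1ccc([C@H]2Oc3cc(OCc4ccccc4)cc(OCOC)c3C[C@@H]2B)cc1OCc1ccccc1.COCOc1ccc([C@@H]2Oc3cc(OCc4ccccc4)cc(OCOC)c3C[C@H]2B)cc1OCc1ccccc1
F3 | step 9 | rac-trans-7-(benzyloxy)-2-[3-(benzyloxy)-4-(methoxymethoxy)phenyl]-5-(methoxymethoxy)chroman-3-ol (both enantiomers) | COCOc1ccc([C@H]2Oc3cc(OCc4ccccc4)cc(OCOC)c3C[C@@H]2O)cc1OCc1ccccc1.COCOc1ccc([C@@H]2Oc3cc(OCc4ccccc4)cc(OCOC)c3C[C@H]2O)cc1OCc1ccccc1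
F4 | step 9 | (2S,3R)-7-(benzyloxy)-2-[3-(benzyloxy)-4-(methoxymethoxy)phenyl]-5-(methoxymethoxy)chroman-3-ol | COCOc1ccc([C@@H]2Oc3cc(OCc4ccccc4)cc(OCOC)c3C[C@H]2O)cc1OCc1ccccc1
F0 | step 14 | none | none
F5 | step 8 | (E)-4-[3-(benzyloxy)-4-(methoxymethoxy)phenyl]but-3-en-2-one | CC(=O)/C=C/c1ccc(OCOC)c(OCc2ccccc2)c1
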